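Assumption: both phenols are carried as benzyl ethers instead of silyl ethers, because the benzyl-protected guaiacyl building blocks 2 and 5 are catalogue compounds and benzyl ethers tolerate aqueous base, diazotisation and t-BuLi. The bond formed, the ring closed and the skeletons of the key step are unchanged. Racemic compounds are drawn as one enantiomer.

## Structural features

Larreantin is a 1,4-naphthoquinone in which quinone ring A (C1 to C4 with C4a and C8a) is fused to benzenoid ring B (C4a, C5 to C8, C8a). Ring A carries a methoxy group at C2 and hydrogen at C3. Ring B carries hydrogen only at C5, a 4-hydroxy-3-methoxybenzyl group (ring D, joined through a CH2) at C6, a methyl group at C7 and a 4-hydroxy-3-methoxyphenyl group (ring C, joined by a biaryl bond) at C8, peri to the C1 carbonyl. There is no stereocentre, so only constitution has to be controlled; the twisted C8–aryl bond carries no descriptor. The fragile parts are the methoxyquinone (a vinylogous ester open to nucleophiles and bases at C2), the two free guaiacol phenols (easily oxidised) and the doubly benzylic CH2. The real difficulty is regiochemical: ring B bears four contiguous carbon substituents (C6, C7, C8, C8a), and the methoxy group must end at C2, on the crowded side next to the peri-aryl group, and not at C3. The key step uses two features: the sequence C1(O)–C2(OMe)–C3(H)–C4(O) is the substitution pattern of a methyl semisquarate, and C8a has a single unsubstituted ortho neighbour, C4a, so a four-carbon unit attached at C8a can close ring A in one direction only.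

## Logic of the disconnections

19 is taken back to 17. The bonds cut are the two phenolic O–CH2Ph bonds, and the quinone is stepped down to the diol level, with 18 lying between. Free phenols and a quinone would not survive organolithium chemistry, and 17 is the oxidation level that the ring expansion delivers. The gain is that deprotection and oxidation merge into one operation. The forward step must hydrogenolyse the benzyl ethers without touching the naphthalene or the diarylmethane, and air must oxidise only the naphthalenediol of 18.

17 is cut at C4–C4a, which opens ring A to the four-membered ring of 15, with 16 as the open-chain link in the forward sense. This is the only cut that reduces ring A to one small C4 building block and ring B to an arene needing a single metalated carbon. The forward step needs a thermal ring opening with the hydroxyl turning outward and closure on C4a. The methoxy-bearing carbon of 15 must be bonded to the carbinol carbon, so that the methoxy group ends at C2.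

15 is cut at the bond between C8a and the carbinol carbon (the future C1), giving nucleophile 14, drawn from 10, and electrophile 13. A carbonyl addition is the direct way to a tertiary aryl carbinol on a cyclobutenone. The gain is full convergence: all of rings B, C and D in one piece, ring A in the other. The demand is clean metalation at the carbon flanked by ring C, and addition to the ketone-like carbonyl of 13 and not to its vinylogous ester carbonyl.

13 is traced to 11 by exchanging the hydrogen at the future C3 for a methoxy group. Forward, one carbonyl is reduced to give 12, and methanol is then lost. The gain is a commercial starting material. The demand is mono-reduction and an acid step mild enough for a sensitive dione.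

10 is traced to 8 by replacing C–I with C–N. The amino group is needed earlier as a para-director and is then turned into the handle for metalation, so one substituent serves twice. The demand is that iodide captures the diazonium ion 9 faster than any other reaction partner, including the neighbouring ring C.

8 is cut at the bond between C6 of ring B and the CH2 group, giving 4 and 6, with 7 as the organometallic form of 6. An sp2–sp3 coupling brings in ring D intact and at the right oxidation level. The demand is tolerance of the free amino group and a single carbon–halogen bond in 4.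

6 comes from 5 by exchange of C–O for C–Cl, a one-step activation of a purchasable alcohol.

4 comes from 3 by cutting the C–Br bond at the position para to nitrogen. The demand is para-selectivity and discrimination between the aniline ring and the dialkoxy ring C.

3 is cut at the biaryl bond between C8 and ring C into 1 and 2. This sets the most hindered aryl–aryl bond first, on the smallest substrate. The demand is a coupling at a bromide flanked by NH2 and CH3.

## Other disconnections considered

Alternative 1: The cut is the C7=C8 bond of ring B, taken at the 5,6-dihydro level. The precursor is keto ketone A1, with the diaryl ketone carbon (C8) on C8a of a 1,2,4-trimethoxybenzene ring A and the methyl ketone (C7) at the end of a three-carbon chain from C4a. Forward, low-valent titanium made from TiCl3 (trivalent titanium) and Zn–Cu would couple the two carbonyl carbons reductively (intramolecular McMurry reaction) to give racemic dihydronaphthalene A2.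
- In its favour: the most crowded bond of the target is made intramolecularly by a reaction that copes with tetrasubstituted alkenes in six-membered rings. Ring A travels as a robust trimethoxyarene. The positions of benzyl, methyl and aryl are fixed by the constitution of A1.
- Against it here: A2 still needs dehydrogenation of C5–C6, oxidative demethylation to the quinone with (NH4)2Ce(NO3)6 (tetravalent cerium, which may also attack the two electron-rich benzyloxy-methoxy rings) and debenzylation. A1 needs an ortho-aroyl group beside a branched side chain on a fully substituted arene. The C6 stereocentre is made only to be destroyed. A large excess of oxophilic titanium may be slowed by the chelating ortho-methoxy groups.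
- Comparison: on structure it is the equal of the chosen plan in fixing the ring B pattern, and arguably better in avoiding a hindered carbanion addition and a sensitive cyclobutenedione. On mechanism the chosen ring expansion gives the oxygen pattern of ring A directly at the hydroquinone level, whereas A2 must be aromatised and oxidised. On step economy the alternative is longer, with at least three operations after its key step against one.

Alternative 2: The cut removes three bonds at once, C4a–C8a, C5–C6 and C7–C8, so that rings A and B arise together. The partners are diyne A3 (a cis-enedione flanked by an ethynyl ketone and an arylethynyl ketone) and butyne A4. Forward, [Rh(cod)2]BF4/BINAP (monovalent rhodium) would mediate a (2+2+2) cyclotrimerisation to larreantin bis(tert-butyldimethylsilyl) ether A5.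
- In its favour: the convergence is the highest of all plans, and A5 is one deprotection from the target at the correct oxidation level.
- Against it here: A3 is a doubly activated bis-ynone whose enedione must stay cis; isomerisation to the trans form would stop ring A from closing, and Michael addition or oligomerisation are likely. Making A3 with the methoxy group on the enedione is itself a multi-step problem. The two ends of A4 (CH2Ar and CH3) differ little, so the C6/C7 orientation is expected to be poorly controlled. Internal monoalkynes are also sluggish partners, which favours self-trimerisation of A3.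
- Comparison: in step economy and convergence this alternative is better than the chosen plan, and it is its equal in delivering the quinone oxidation level. On structure and mechanism the chosen plan is safer: there the C6/C7 pattern is built in a fixed order on the aniline and ring closure has only one possible site.

Alternative 3: The cut removes C5–C6 and C7–C8 of ring B. The partners are ortho-benzyl benzaldehyde A6 (aldehyde carbon = C5, diarylmethane carbon = C8) and ynone A7 (carbonyl-bearing alkyne carbon = C6, methyl-bearing alkyne carbon = C7). Forward, irradiation at 365 nm would enolise A6 to a hydroxy-ortho-quinodimethane, which adds to A7 in a Diels–Alder reaction; acid then removes water to give naphthalene A8.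
- In its favour: two fragments of similar size are joined and ring B is made with all three substituents in one operation. The orientation should be well defined, since the hydroxyl-bearing terminus pairs with the carbonyl-bearing alkyne carbon and so puts the aroyl group on C6.
- Against it here: the reactive dienol must carry an aryl group on its second terminus, and the forming C7–C8 bond joins an aryl-bearing carbon to a methyl-bearing alkyne carbon, a hindered pairing with an internal ynone. A8 then needs deoxygenation of a hindered diaryl ketone to the CH2 group, oxidative demethylation to the quinone and debenzylation.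
- Comparison: in convergence and in regiochemical definition of the key step this plan is the equal of the chosen one. On mechanism it rests on a photochemical step on a crowded substrate, against a thermal unimolecular ring expansion. On step economy it is behind, with three or more operations after the key step against one.

Key step: step 8

## Route

Step 1
Reactants: 1 2-bromo-3-methylaniline; 2 (4-benzyloxy-3-methoxyphenyl)boronic acid
Product: 3 2-(4-benzyloxy-3-methoxyphenyl)-3-methylaniline
Conditions: Pd(OAc)2 (2 mol %), SPhos (4 mol %), K3PO4, toluene/H2O, 90 °C
Reagents that add atoms: none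
Why: Suzuki–Miyaura coupling; the bulky biarylphosphine SPhos supports oxidative addition and reductive elimination at the electron-rich bromide flanked by NH2 and CH3, and the free amino group and the benzyl ether are inert to aqueous phosphate.

Step 2
Reactants: 3 2-(4-benzyloxy-3-methoxyphenyl)-3-methylaniline
Product: 4 4-bromo-2-(4-benzyloxy-3-methoxyphenyl)-3-methylaniline
Conditions: NBS (1.0 equiv), DMF, −20 → 0 °C
Reagents that add atoms: N-bromosuccinimide, O=C1CCC(=O)N1Br
Why: Electrophilic aromatic bromination; the free amino group directs to its open para position, and the aniline ring is far more nucleophilic than the dialkoxy ring C, so one equivalent of NBS at low temperature should give the monobromide at that carbon.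

Step 3
Reactants: 5 (4-benzyloxy-3-methoxyphenyl)methanol
Product: 6 1-benzyloxy-4-(chloromethyl)-2-methoxybenzene
Conditions: SOCl2, CH2Cl2, 0 °C → rt
Reagents that add atoms: thionyl chloride, O=S(Cl)Cl
Why: Deoxychlorination of an electron-rich benzylic alcohol through its chlorosulfite (nucleophilic substitution helped by the para oxygen); aryl benzyl and methyl ethers are stable to the HCl released at this temperature.

Step 4
Reactants: 6 1-benzyloxy-4-(chloromethyl)-2-methoxybenzene; 4 4-bromo-2-(4-benzyloxy-3-methoxyphenyl)-3-methylaniline
Product: 8 2-(4-benzyloxy-3-methoxyphenyl)-4-[(4-benzyloxy-3-methoxyphenyl)methyl]-3-methylaniline, via benzylzinc chloride 7 (not isolated)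
Conditions: Zn dust, LiCl, THF, 25 °C; then 4, Pd(OAc)2 (2 mol %), SPhos (4 mol %), THF, 25 → 50 °C
Reagents that add atoms: none
Why: LiCl-promoted zinc insertion into the benzylic chloride gives 7 with little homocoupling; Negishi coupling at the only C–Br bond of 4 tolerates the unprotected aniline because a benzylic zinc reagent is too weakly basic to deprotonate it.

Step 5
Reactants: 8 2-(4-benzyloxy-3-methoxyphenyl)-4-[(4-benzyloxy-3-methoxyphenyl)methyl]-3-methylaniline
Product: 10 2-(4-benzyloxy-3-methoxyphenyl)-4-[(4-benzyloxy-3-methoxyphenyl)methyl]-1-iodo-3-methylbenzene, via arenediazonium tosylate 9 (not isolated)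
Conditions: t-BuONO, p-TsOH·H2O, MeCN, 0 °C; then KI, H2O, 0 °C → rt
Reagents that add atoms: potassium iodide, [K+].[I-]
Why: Diazotisation followed by iododediazoniation (copper-free Sandmeyer-type reaction): iodide reduces the diazonium ion by electron transfer and the aryl radical picks up iodine; the tosylate counter-ion gives a soluble, fairly stable diazonium salt in acetonitrile, and benzyl ethers tolerate the sulfonic acid.

Step 6
Reactants: 11 dimethyl squarate (3,4-dimethoxycyclobut-3-ene-1,2-dione)
Product: 13 methyl semisquarate (3-methoxycyclobut-3-ene-1,2-dione), via hydroxycyclobutenone 12 (not isolated)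
Conditions: LiAlH(OtBu)3, THF, −78 → −20 °C; then conc. HCl (cat.), CH2Cl2, rt
Reagents that add atoms: none
Why: The bulky hydride reduces one carbonyl only (1,2-reduction) to 12; acid then ionises the allylic hydroxyl, water adds at the methoxy-stabilised end of the allyl cation and methanol is lost (allylic transposition with vinylogous ester hydrolysis), leaving hydrogen where a methoxy group stood.

Step 7
Reactants: 10 2-(4-benzyloxy-3-methoxyphenyl)-4-[(4-benzyloxy-3-methoxyphenyl)methyl]-1-iodo-3-methylbenzene; 13 methyl semisquarate
Product: 15 racemic 4-{2-(4-benzyloxy-3-methoxyphenyl)-4-[(4-benzyloxy-3-methoxyphenyl)methyl]-3-methylphenyl}-4-hydroxy-3-methoxycyclobut-2-en-1-one, via aryllithium 14 (not isolated)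
Conditions: t-BuLi (2.0 equiv), THF, −78 °C; then cannulation into 13 (1.3 equiv), THF, −78 °C; NH4Cl (aq)
Reagents that add atoms: none
Why: Iodine–lithium exchange outruns any deprotonation at −78 °C, and the aryllithium adds 1,2 to the carbonyl of 13 that adjoins the methoxy-bearing carbon, because the other carbonyl is deactivated as a vinylogous ester; inverse addition to an excess of 13 limits double addition. The carbinol centre forms as a racemate and is removed again in step 8.

Step 8
Reactants: 15 racemic 4-aryl-4-hydroxy-3-methoxycyclobut-2-en-1-one (aryl = ring B with rings C and D as benzyl ethers)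
Product: 17 8-(4-benzyloxy-3-methoxyphenyl)-6-[(4-benzyloxy-3-methoxyphenyl)methyl]-2-methoxy-7-methylnaphthalene-1,4-diol, via dienylketene 16 (not isolated)
Conditions: p-xylene (degassed), 138 °C, Ar; crude 17 carried on under Ar
Reagents that add atoms: none
Why: Heat opens the cyclobutenone by a conrotatory 4π electrocyclic cleavage of the bond between the carbonyl carbon and the carbinol carbon, giving dienylketene 16. The hydroxyl, the stronger donor, turns outward, so the aryl group turns inward and ends cis to the ketene. A six-electron electrocyclisation then joins the ketene carbon (the future C4) to C4a and closes the six-membered ring A, and enolisation of the cyclohexadienone gives the aromatic diol 17. The closest known reaction type is the thermal ring expansion of squarate-derived 4-aryl-4-hydroxycyclobutenones to naphthalene-1,4-diols. No stereocentre is formed, and the carbinol centre of 15 disappears. The selectivity needed is regiochemical: closure must reach C4a, which is secured because C8 already carries ring C and leaves C4a as the only unsubstituted ortho position, while the outward rotation of the hydroxyl places the ketene on the aryl side. The methoxy group ends at C2, next to C1, because in 15 its carbon is bonded to the carbinol carbon. Benzyl ethers and the diarylmethane are inert at this temperature, and exclusion of oxygen keeps the product at the diol level.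

Step 9
Reactants: 17 8-(4-benzyloxy-3-methoxyphenyl)-6-[(4-benzyloxy-3-methoxyphenyl)methyl]-2-methoxy-7-methylnaphthalene-1,4-diol
Product: 19 larreantin (8-(4-hydroxy-3-methoxyphenyl)-6-[(4-hydroxy-3-methoxyphenyl)methyl]-2-methoxy-7-methylnaphthalene-1,4-dione), via larreantin hydroquinone 18 (not isolated)
Conditions: H2 (1 atm), Pd/C, EtOAc/MeOH, rt; filtration under Ar; then air, rt
Reagents that add atoms: none
Why: Hydrogenolysis of the two aryl benzyl ethers over Pd/C; any quinone formed beforehand by adventitious air is reduced back to the diol. The electron-rich 2-methoxynaphthalene-1,4-diol 18 is then autoxidised by air to the quinone, while the guaiacol phenols, which need much stronger oxidants, should remain untouched.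

## Compound list

1 | 2-bromo-3-methylaniline | Cc1cccc(N)c1Br | starting material
2 | (4-benzyloxy-3-methoxyphenyl)boronic acid | COc1cc(B(O)O)ccc1OCc1ccccc1 | starting material
3 | 2-(4-benzyloxy-3-methoxyphenyl)-3-methylaniline | Cc1cccc(N)c1-c1ccc(OCc2ccccc2)c(OC)c1 | intermediate
4 | 4-bromo-2-(4-benzyloxy-3-methoxyphenyl)-3-methylaniline | Cc1c(Br)ccc(N)c1-c1ccc(OCc2ccccc2)c(OC)c1 | intermediate
5 | (4-benzyloxy-3-methoxyphenyl)methanol | COc1cc(CO)ccc1OCc1ccccc1 | starting material
6 | 1-benzyloxy-4-(chloromethyl)-2-methoxybenzene | COc1cc(CCl)ccc1OCc1ccccc1 | intermediate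
7 | (4-benzyloxy-3-methoxybenzyl)zinc chloride (LiCl complex in THF, not isolated) | COc1cc(C[Zn]Cl)ccc1OCc1ccccc1 | intermediate
8 | 2-(4-benzyloxy-3-methoxyphenyl)-4-[(4-benzyloxy-3-methoxyphenyl)methyl]-3-methylaniline | Cc1c(Cc2ccc(OCc3ccccc3)c(OC)c2)ccc(N)c1-c1ccc(OCc2ccccc2)c(OC)c1 | intermediate
9 | 2-(4-benzyloxy-3-methoxyphenyl)-4-[(4-benzyloxy-3-methoxyphenyl)methyl]-3-methylbenzenediazonium 4-methylbenzenesulfonate (not isolated) | Cc1c(Cc2ccc(OCc3ccccc3)c(OC)c2)ccc([N+]#N)c1-c1ccc(OCc2ccccc2)c(OC)c1.Cc1ccc(S(=O)(=O)[O-])cc1 | intermediate
10 | 2-(4-benzyloxy-3-methoxyphenyl)-4-[(4-benzyloxy-3-methoxyphenyl)methyl]-1-iodo-3-methylbenzene | Cc1c(Cc2ccc(OCc3ccccc3)c(OC)c2)ccc(I)c1-c1ccc(OCc2ccccc2)c(OC)c1 | intermediate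
11 | dimethyl squarate (3,4-dimethoxycyclobut-3-ene-1,2-dione) | COC1=C(OC)C(=O)C1=O | starting material
12 | 4-hydroxy-2,3-dimethoxycyclobut-2-en-1-one (racemic, one enantiomer drawn, not isolated) | COC1=C(OC)[C@@H](O)C1=O | intermediate
13 | methyl semisquarate (3-methoxycyclobut-3-ene-1,2-dione) | COC1=CC(=O)C1=O | intermediate
14 | {2-(4-benzyloxy-3-methoxyphenyl)-4-[(4-benzyloxy-3-methoxyphenyl)methyl]-3-methylphenyl}lithium (not isolated) | [Li]c1ccc(Cc2ccc(OCc3ccccc3)c(OC)c2)c(C)c1-c1ccc(OCc2ccccc2)c(OC)c1 | intermediate
15 | 4-{2-(4-benzyloxy-3-methoxyphenyl)-4-[(4-benzyloxy-3-methoxyphenyl)methyl]-3-methylphenyl}-4-hydroxy-3-methoxycyclobut-2-en-1-one (racemic, one enantiomer drawn) | COC1=CC(=O)[C@@]1(O)c1ccc(Cc2ccc(OCc3ccccc3)c(OC)c2)c(C)c1-c1ccc(OCc2ccccc2)c(OC)c1 | intermediate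
16 | (Z)-4-aryl-4-hydroxy-3-methoxybuta-1,3-dien-1-one, aryl as in 15 and cis to the ketenyl carbon (not isolated) | O=C=C/C(OC)=C(O)\c1ccc(Cc2ccc(OCc3ccccc3)c(OC)c2)c(C)c1-c1ccc(OCc2ccccc2)c(OC)c1 | intermediate
17 | 8-(4-benzyloxy-3-methoxyphenyl)-6-[(4-benzyloxy-3-methoxyphenyl)methyl]-2-methoxy-7-methylnaphthalene-1,4-diol | COc1cc(O)c2cc(Cc3ccc(OCc4ccccc4)c(OC)c3)c(C)c(-c3ccc(OCc4ccccc4)c(OC)c3)c2c1O | intermediate
18 | larreantin hydroquinone, 8-(4-hydroxy-3-methoxyphenyl)-6-[(4-hydroxy-3-methoxyphenyl)methyl]-2-methoxy-7-methylnaphthalene-1,4-diol (not isolated) | COc1cc(O)c2cc(Cc3ccc(O)c(OC)c3)c(C)c(-c3ccc(O)c(OC)c3)c2c1O | intermediate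
19 | larreantin, 8-(4-hydroxy-3-methoxyphenyl)-6-[(4-hydroxy-3-methoxyphenyl)methyl]-2-methoxy-7-methylnaphthalene-1,4-dione | COC1=CC(=O)c2cc(Cc3ccc(O)c(OC)c3)c(C)c(-c3ccc(O)c(OC)c3)c2C1=O | target

## Step count and least certain steps

Total step count: 9. Longest linear sequence: 7 steps (steps 1, 2, 4, 5, 7, 8 and 9, from 1). Steps 3 and 6 are side branches of one step each.

Step 8 (key step). The 6π closure forces ring C at C8 against the new C1 hydroxyl, and this peri compression may slow it. The dienylketene could then be diverted into dimerisation, capture by the free hydroxyl of a second molecule, or lactonisation to a furanone after inward rotation of the hydroxyl. The fallback sets out from 15 and comes back at 17. Silylation of the tertiary hydroxyl (TMSCl, imidazole, DMF) would give racemic 4-aryl-3-methoxy-4-(trimethylsilyloxy)cyclobut-2-en-1-one F1. On heating in xylene the silyloxy group still turns outward, but no free hydroxyl can intercept the ketene, and the product should be the C1-O-trimethylsilyl ether of the naphthalenediol F2. Mild acidic methanolysis (citric acid, MeOH) of this labile aryl silyl ether returns 17.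

Step 7. The small, unhindered electrophile 13 may be lost by displacement of its methoxy group (addition–elimination at the alkoxy-bearing carbon), by attack at the vinylogous ester carbonyl, by double addition or by base-induced oligomerisation. The hindered aryllithium may also add only slowly. The fallback sets out from 10, through 14, and comes back at 19; it replaces 13 by its tert-butyl analogue and installs the methyl ether at the end.
- Commercial di-tert-butyl squarate is reduced with LiAlH(OtBu)3 to 2,3-di-tert-butoxy-4-hydroxycyclobut-2-en-1-one F3, which TFAA converts into tert-butyl semisquarate F4.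
- Addition of 14 to F4 gives the tert-butoxy cyclobutenone F5.
- Ring expansion as in step 8 gives the 2-tert-butoxy naphthalenediol F6.
- Hydrogenolysis and aerobic oxidation as in step 9 give the 2-tert-butoxy quinone F7.
- Methanolic HCl at reflux cleaves the tert-butyl enol ether to the 2-hydroxyquinone F8 and etherifies it in the same pot (acid-catalysed etherification of a 2-hydroxy-1,4-naphthoquinone), giving 19.

Step 5. Iodide transfer may have to compete with hydrodediazoniation, hydrolysis to the phenol, or attack of the diazonium group on the neighbouring electron-rich ring C at the position para to its methoxy group. The fallback sets out from 8 and comes back at 10. Diazonium salt 9 is generated as in the first stage of step 5 and poured at once into pyrrolidine/K2CO3 at 0 °C, which traps it as the aryl triazene F9. This stable compound is purified and heated with MeI (110 °C, sealed tube), which releases the diazonium ion only in the presence of a high iodide concentration and gives 10.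

Step 9. The re-oxidation may stall or lose selectivity, since autoxidation of a polyphenolic diol in the presence of peroxide and palladium residues may be slow or touch the guaiacol rings; debenzylation may also be incomplete. The fallback sets out from 17 and comes back at 19. Oxidation of 17 with Ag2O in CH2Cl2 would give larreantin dibenzyl ether F10, a stable quinone that can be purified. Its benzyl ethers are then removed without any reduction by BCl3 with pentamethylbenzene as cation scavenger at −78 °C, giving 19.

## Further compounds

F1 | step 8 | 4-{2-(4-benzyloxy-3-methoxyphenyl)-4-[(4-benzyloxy-3-methoxyphenyl)methyl]-3-methylphenyl}-3-methoxy-4-(trimethylsilyloxy)cyclobut-2-en-1-one (racemic, one enantiomer drawn) | COC1=CC(=O)[C@@]1(O[Si](C)(C)C)c1ccc(Cc2ccc(OCc3ccccc3)c(OC)c2)c(C)c1-c1ccc(OCc2ccccc2)c(OC)c1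
F2 | step 8 | 5-(4-benzyloxy-3-methoxyphenyl)-7-[(4-benzyloxy-3-methoxyphenyl)methyl]-3-methoxy-6-methyl-4-(trimethylsilyloxy)naphthalen-1-ol (C1-O-silyl ether of 17 in larreantin numbering) | COc1cc(O)c2cc(Cc3ccc(OCc4ccccc4)c(OC)c3)c(C)c(-c3ccc(OCc4ccccc4)c(OC)c3)c2c1O[Si](C)(C)C
F3 | step 7 | 2,3-di-tert-butoxy-4-hydroxycyclobut-2-en-1-one (racemic, one enantiomer drawn) | CC(C)(C)OC1=C(OC(C)(C)C)[C@@H](O)C1=O
F4 | step 7 | tert-butyl semisquarate (3-tert-butoxycyclobut-3-ene-1,2-dione) | CC(C)(C)OC1=CC(=O)C1=O
F5 | step 7 | 3-tert-butoxy-4-{2-(4-benzyloxy-3-methoxyphenyl)-4-[(4-benzyloxy-3-methoxyphenyl)methyl]-3-methylphenyl}-4-hydroxycyclobut-2-en-1-one (racemic, one enantiomer drawn) | CC(C)(C)OC1=CC(=O)[C@@]1(O)c1ccc(Cc2ccc(OCc3ccccc3)c(OC)c2)c(C)c1-c1ccc(OCc2ccccc2)c(OC)c1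
F6 | step 7 | 2-tert-butoxy-8-(4-benzyloxy-3-methoxyphenyl)-6-[(4-benzyloxy-3-methoxyphenyl)methyl]-7-methylnaphthalene-1,4-diol | CC(C)(C)Oc1cc(O)c2cc(Cc3ccc(OCc4ccccc4)c(OC)c3)c(C)c(-c3ccc(OCc4ccccc4)c(OC)c3)c2c1O
F7 | step 7 | 2-tert-butoxy-8-(4-hydroxy-3-methoxyphenyl)-6-[(4-hydroxy-3-methoxyphenyl)methyl]-7-methylnaphthalene-1,4-dione | CC(C)(C)OC1=CC(=O)c2cc(Cc3ccc(O)c(OC)c3)c(C)c(-c3ccc(O)c(OC)c3)c2C1=O
F8 | step 7 | 2-hydroxy-8-(4-hydroxy-3-methoxyphenyl)-6-[(4-hydroxy-3-methoxyphenyl)methyl]-7-methylnaphthalene-1,4-dione | OC1=CC(=O)c2cc(Cc3ccc(O)c(OC)c3)c(C)c(-c3ccc(O)c(OC)c3)c2C1=O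
F9 | step 5 | (E)-1-{2-(4-benzyloxy-3-methoxyphenyl)-4-[(4-benzyloxy-3-methoxyphenyl)methyl]-3-methylphenyl}-2-(pyrrolidin-1-yl)diazene (aryl triazene) | Cc1c(Cc2ccc(OCc3ccccc3)c(OC)c2)ccc(/N=N/N2CCCC2)c1-c1ccc(OCc2ccccc2)c(OC)c1
F10 | step 9 | larreantin dibenzyl ether, 8-(4-benzyloxy-3-methoxyphenyl)-6-[(4-benzyloxy-3-methoxyphenyl)methyl]-2-methoxy-7-methylnaphthalene-1,4-dione | COC1=CC(=O)c2cc(Cc3ccc(OCc4ccccc4)c(OC)c3)c(C)c(-c3ccc(OCc4ccccc4)c(OC)c3)c2C1=O
A1 | alternative 1 | 3-[(4-benzyloxy-3-methoxyphenyl)methyl]-4-[2-(4-benzyloxy-3-methoxybenzoyl)-3,4,6-trimethoxyphenyl]butan-2-one (racemic, one enantiomer drawn) | COc1cc(OC)c(C[C@@H](Cc2ccc(OCc3ccccc3)c(OC)c2)C(C)=O)c(C(=O)c2ccc(OCc3ccccc3)c(OC)c2)c1OC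
A2 | alternative 1 | 8-(4-benzyloxy-3-methoxyphenyl)-6-[(4-benzyloxy-3-methoxyphenyl)methyl]-1,2,4-trimethoxy-7-methyl-5,6-dihydronaphthalene (racemic, one enantiomer drawn) | COc1cc(OC)c2C[C@@H](Cc3ccc(OCc4ccccc4)c(OC)c3)C(C)=C(c3ccc(OCc4ccccc4)c(OC)c3)c2c1OC
A3 | alternative 2 | 1-[4-(tert-butyldimethylsilyloxy)-3-methoxyphenyl]-4-methoxyoct-4-ene-1,7-diyne-3,6-dione with the two carbonyl groups cis | C#CC(=O)/C=C(OC)\C(=O)C#Cc1ccc(O[Si](C)(C)C(C)(C)C)c(OC)c1
A4 | alternative 2 | tert-butyl[4-(but-2-yn-1-yl)-2-methoxyphenoxy]dimethylsilane | CC#CCc1ccc(O[Si](C)(C)C(C)(C)C)c(OC)c1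
A5 | alternative 2 | larreantin bis(tert-butyldimethylsilyl) ether | COC1=CC(=O)c2cc(Cc3ccc(O[Si](C)(C)C(C)(C)C)c(OC)c3)c(C)c(-c3ccc(O[Si](C)(C)C(C)(C)C)c(OC)c3)c2C1=O
A6 | alternative 3 | 2-[(4-benzyloxy-3-methoxyphenyl)methyl]-3,4,6-trimethoxybenzaldehyde | COc1cc(OC)c(C=O)c(Cc2ccc(OCc3ccccc3)c(OC)c2)c1OC
A7 | alternative 3 | 1-(4-benzyloxy-3-methoxyphenyl)but-2-yn-1-one | CC#CC(=O)c1ccc(OCc2ccccc2)c(OC)c1
A8 | alternative 3 | (4-benzyloxy-3-methoxyphenyl)[8-(4-benzyloxy-3-methoxyphenyl)-1,2,4-trimethoxy-7-methylnaphthalen-6-yl]methanone | COc1cc(OC)c2cc(C(=O)c3ccc(OCc4ccccc4)c(OC)c3)c(C)c(-c3ccc(OCc4ccccc4)c(OC)c3)c2c1OC
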